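**Assumptions**
- 3-Methyltetronic acid and 4-methoxy-3-methylfuranone are made rather than bought.
- (–)-(NMI)₂ZrCl₂ is assumed to deliver the (R)-2-methyl alcohol. If (S) is obtained, the (+)-catalyst is used instead.
- The asymmetric carboalumination is assumed to reach about 90% ee. Any shortfall is removed by preparative chiral HPLC of alcohol 10, which is not a chemical step.

**Retrosynthesis**
1. Target ⇐ O-demethylation of the (Z)-5-ylidene 4-methoxytetronate. This comes from a vinylogous aldol and E1cB dehydration of lithiated 4-methoxy-3-methylfuranone (5, built by Dieckmann cyclisation) with the α-methyl aldehyde 18.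
2. Aldehyde 18 ⇐ B-alkyl Suzuki coupling of the (E)-vinyl iodide 10 with the alkylborane from 4-vinyl-2-(3-furylmethyl)furan (16). The furans are carried in preformed from furfural-derived 4-bromofurfural and 3-bromofuran.
3. Key step: the achiral enyne 8 becomes an (E)-vinyl iodide by carboalumination. Zr-catalysed asymmetric carboalumination (ZACA) of its prochiral terminal alkene then breaks the mirror symmetry and sets the CH(CH₃) centre as (R), giving 10.
4. Ring order: the two furans are already present. The tetronate ring forms first (Dieckmann), then the exocyclic Z-alkene (aldol/elimination).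

**Route**

Step 1
Reactants: 1 methyl glycolate; 2 propionyl chloride
Product: 3 methyl 2-(propanoyloxy)acetate
Conditions: pyridine, CH₂Cl₂, 0 °C → rt
Reagents that add atoms: none
Why: Simple O-acylation of the alcohol (Schotten–Baumann-type esterification) installs the propionyl group that becomes C-3 and its methyl.

Step 2
Reactants: 3
Product: 4 3-methyltetronic acid (4-hydroxy-3-methylfuran-2(5H)-one)
Conditions: KOtBu (2.2 equiv), THF, 0 °C → rt; then aq. HCl
Reagents that add atoms: none
Why: The propionate enolate attacks the methyl ester in a Dieckmann (Lacey–Dieckmann) cyclisation and loses MeO⁻; the product is trapped as the tetronate, so no stereocentre is formed.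

Step 3
Reactants: 4
Product: 5 4-methoxy-3-methylfuran-2(5H)-one
Conditions: TMSCHN₂, MeOH/PhMe, 0 °C → rt
Reagents that add atoms: TMSCHN₂, C[Si](C)(C)C=[N+]=[N-] (adds CH₃)
Why: The strongly acidic vinylogous acid (pKa about 4) is O-methylated selectively by diazoalkane methylation.

Step 4
Reactants: 6 5-bromopent-1-ene; 7 lithium acetylide–ethylenediamine complex
Product: 8 hept-1-en-6-yne
Conditions: DMSO, rt, 12 h
Reagents that add atoms: none
Why: SN2 alkylation of an acetylide with a primary bromide gives the achiral enyne; the terminal alkene is the prochiral site for the key step.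

Step 5
Reactants: 8
Product: 9 (E)-1-iodo-2-methylhepta-1,6-diene
Conditions: Me₃Al (2 equiv), Cp₂ZrCl₂ (10 mol%), ClCH₂CH₂Cl, 0 °C → rt; then I₂, THF, –30 °C
Reagents that add atoms: Me₃Al, C[Al](C)C (adds CH₃); I₂, II (adds I)
Why: Negishi carboalumination is a syn-methylalumination of the terminal alkyne, which reacts much faster than the terminal alkene. Iodinolysis with retention gives the E-trisubstituted vinyl iodide, whose geometry is the one in the target.

Step 6
Reactants: 9
Product: 10 (2R,6E)-7-iodo-2,6-dimethylhept-6-en-1-ol
Conditions: Me₃Al (3 equiv), (–)-(NMI)₂ZrCl₂ (5 mol%), CH₂Cl₂, 23 °C, 24 h; then dry O₂, 0 °C; aq. workup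
Reagents that add atoms: Me₃Al, C[Al](C)C (adds CH₃); O₂, O=O (adds OH oxygen)
Why: Proposed new method: chiral zirconocene-catalysed asymmetric methylalumination (ZACA) of the terminal alkene puts Me on the internal carbon and Al on CH₂, fixing the (R) centre by enantiotopic-face selection. The CH₂–Al bond is then oxidised to CH₂OH by O₂. The closest known reaction is Negishi's ZACA of 1-alkenes. The new element is that the substrate carries a vinyl iodide, which is assumed inert to Zr–Me/AlMe₃ at rt.

Step 7
Reactants: 11 3-bromofuran; 12 4-bromofuran-2-carbaldehyde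
Product: 13 (4-bromofuran-2-yl)(furan-3-yl)methanol
Conditions: n-BuLi (1.05 equiv), Et₂O, –78 °C (Li–Br exchange); then add 12, –78 °C → –40 °C
Reagents that add atoms: none (n-BuLi leaves only Li/Bu in by-products)
Why: The 3-furyllithium adds to the aldehyde (Li–Br exchange then 1,2-addition), and the C-4 bromide survives at –78 °C.

Step 8
Reactants: 13
Product: 14 4-bromo-2-(furan-3-ylmethyl)furan
Conditions: Et₃SiH (3 equiv), TFA (3 equiv), CH₂Cl₂, –20 → 0 °C
Reagents that add atoms: none
Why: Ionic hydrogenation of a doubly heteroaryl-stabilised carbocation converts the carbinol to CH₂ and gives the 2,4-disubstituted difurylmethane.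

Step 9
Reactants: 14; 15 potassium vinyltrifluoroborate
Product: 16 2-(furan-3-ylmethyl)-4-vinylfuran
Conditions: PdCl₂(dppf)·CH₂Cl₂ (5 mol%), Et₃N, i-PrOH/H₂O (9:1), 80 °C, BHT
Reagents that add atoms: none (the vinyl group comes from 15)
Why: Suzuki–Miyaura vinylation of the 4-bromofuran; the vinylfuran is used at once because it is prone to polymerisation.

Step 10
Reactants: 16; 10
Product: 17 (2R,6E)-9-[5-(furan-3-ylmethyl)furan-3-yl]-2,6-dimethylnon-6-en-1-ol
Conditions: 9-BBN dimer (THF, rt, 3 h); then 10, PdCl₂(dppf) (5 mol%), aq. K₃PO₄, THF/DMF, 50 °C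
Reagents that add atoms: none (the boron is lost)
Why: Anti-Markovnikov hydroboration of the vinylfuran gives a primary B-alkyl-9-BBN, and B-alkyl Suzuki coupling with the vinyl iodide joins C8–C9 with retention of E geometry; the (R) centre is untouched.

Step 11
Reactants: 17
Product: 18 (2R,6E)-9-[5-(furan-3-ylmethyl)furan-3-yl]-2,6-dimethylnon-6-enal
Conditions: Dess–Martin periodinane, NaHCO₃, CH₂Cl₂, 0 °C, 1 h
Reagents that add atoms: none
Why: Buffered, mild oxidation of the primary alcohol avoids epimerisation of the α-methyl centre and leaves the furans and alkene intact.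

Step 12
Reactants: 5; 18
Product: 19 5-[1-hydroxy-(2R)-2-methyl-…-alkyl]-4-methoxy-3-methylfuran-2(5H)-one, a mixture of diastereomers at the two new centres that are destroyed in the next step
Conditions: LDA (1.05 equiv relative to 5), THF, –78 °C, 30 min; then 18, –78 °C, 1 h
Reagents that add atoms: none
Why: Vinylogous aldol of the C-5 lithiated 4-methoxytetronate (γ-deprotonation) with the aldehyde at –78 °C; the new stereocentres are transient and the α-centre is preserved.

Step 13
Reactants: 19
Product: 20 (Z)-4-methoxy-3-methyl-5-alkylidenefuran-2(5H)-one (the O-methyl ether of the target)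
Conditions: MsCl, Et₃N, CH₂Cl₂, 0 °C; then DBU (2 equiv), 0 °C → rt
Reagents that add atoms: none (the mesylate is lost)
Why: Mesylation then base-induced elimination (E1cB-type dehydration) gives the thermodynamically favoured Z-ylidene, with the chain cis to the ring oxygen and away from the C4–OMe.

Step 14
Reactants: 20
Product: 21 target
Conditions: LiI (10 equiv), pyridine, 90 °C, 3 h; then aq. citric acid
Reagents that add atoms: none (the methyl is lost as MeI)
Why: SN2 dealkylation at the O-methyl carbon, with tetronate as a good leaving group (as in LiI cleavage of methyl esters), releases the 4-hydroxy tetronic acid without touching the furans, the trisubstituted alkene or the stereocentre.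

**Compound list**

| No. | Name | SMILES | Role |
|---|---|---|---|
| 1 | methyl glycolate | COC(=O)CO | starting material |
| 2 | propionyl chloride | CCC(=O)Cl | starting material |
| 3 | methyl 2-(propanoyloxy)acetate | CCC(=O)OCC(=O)OC | intermediate |
| 4 | 3-methyltetronic acid | CC1=C(O)COC1=O | intermediate |
| 5 | 4-methoxy-3-methylfuran-2(5H)-one | COC1=C(C)C(=O)OC1 | intermediate |
| 6 | 5-bromopent-1-ene | C=CCCCBr | starting material |
| 7 | lithium acetylide–ethylenediamine | [Li]C#C | starting material |
| 8 | hept-1-en-6-yne | C=CCCCC#C | intermediate |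
| 9 | (E)-1-iodo-2-methylhepta-1,6-diene | I/C=C(\C)CCCC=C | intermediate |
| 10 | (2R,6E)-7-iodo-2,6-dimethylhept-6-en-1-ol | OC[C@H](C)CCC/C(C)=C/I | intermediate |
| 11 | 3-bromofuran | Brc1ccoc1 | starting material |
| 12 | 4-bromofuran-2-carbaldehyde | O=Cc1cc(Br)co1 | starting material |
| 13 | (4-bromofuran-2-yl)(furan-3-yl)methanol | OC(c1cc(Br)co1)c1ccoc1 | intermediate |
| 14 | 4-bromo-2-(furan-3-ylmethyl)furan | Brc1coc(Cc2ccoc2)c1 | intermediate |
| 15 | potassium vinyltrifluoroborate | C=C[B-](F)(F)F.[K+] | starting material |
| 16 | 2-(furan-3-ylmethyl)-4-vinylfuran | C=Cc1coc(Cc2ccoc2)c1 | intermediate |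
| 17 | (2R,6E)-9-[5-(furan-3-ylmethyl)furan-3-yl]-2,6-dimethylnon-6-en-1-ol | OC[C@H](C)CCC/C(C)=C/CCc1coc(Cc2ccoc2)c1 | intermediate |
| 18 | (2R,6E)-9-[5-(furan-3-ylmethyl)furan-3-yl]-2,6-dimethylnon-6-enal | O=C[C@H](C)CCC/C(C)=C/CCc1coc(Cc2ccoc2)c1 | intermediate |
| 19 | aldol adduct, (R) chain centre, two undefined new centres | COC1=C(C)C(=O)OC1C(O)[C@H](C)CCC/C(C)=C/CCc2coc(Cc3ccoc3)c2 | intermediate |
| 20 | (Z)-4-O-methyl ylidene tetronate | CC1=C(OC)/C(=C/[C@H](C)CCC/C(C)=C/CCc2coc(Cc3ccoc3)c2)OC1=O | intermediate |
| 21 | target, CID54702820 | CC1=C(O)/C(=C/[C@H](C)CCC/C(C)=C/CCc2coc(Cc3ccoc3)c2)OC1=O | target |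

**Total step count:** 14 steps. **Longest linear sequence:** 8 steps (4→5→6→10→11→12→13→14, or equivalently 7→8→9→10→…→14).

**Three steps most likely to fail**
1. **Step 6 (ZACA with a vinyl iodide present; ee about 90% at best).** The catalyst may be incompatible with the vinyl iodide, or the ee may be too low. Fallback: set the centre by lipase desymmetrisation of 2-methylpropane-1,3-diol to the monoacetate, then elaborate it by iodination and coupling to the same alcohol, with the vinyl iodide built afterwards.
2. **Step 8 (TFA/Et₃SiH deoxygenation of a difurylcarbinol).** The acid-sensitive furans may oligomerise. Fallback: convert carbinol 13 to its xanthate and deoxygenate by Barton–McCombie radical chemistry, which is acid-free.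
3. **Step 14 (nucleophilic O-demethylation at 90 °C).** The ylidene lactone or the polyene may degrade, or epimerisation may occur. Fallback: remake the tetronate as the 4-O-allyl ether (Mitsunobu with allyl alcohol) in place of the methyl ether, and remove it with Pd(PPh₃)₄/morpholine at rt.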